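**Retrosynthetic overview**
- The strategy rests on the oxolane ring: O1–C5H2 is unsubstituted and sits next to C4, whose arylmethyl group can be read as a reduced (E)-styrene. The C4–C5 bond is therefore cut to an O–CH2 radical and a styrene acceptor (5-exo closure).
- The radical precursor is the (phenylselanyl)methyl ether of a homoallylic alcohol that already carries C3 and the silyl-protected carbinol centre.
- These two centres come from an Evans syn aldol of an (E)-4-arylbut-3-enoyl oxazolidinone with O-benzylsyringaldehyde, followed by silylation and reductive removal of the auxiliary.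
- The acyl unit comes from a Wittig reaction of O-benzylsyringaldehyde with (2-carboxyethyl)triphenylphosphonium bromide.
- Ring order: the oxolane is the only ring built and is closed in step 8; desilylation and hydrogenolysis follow.

Key step: step 8

Remark: the oxolane is numbered O1, C2, C3 (carbinol-bearing), C4 (arylmethyl-bearing), C5; (S)-4-benzyloxazolidin-2-one, benzyl bromide and the silyl triflate are taken as commercial.

**Step 1**
Reactants: 1 syringaldehyde (4-hydroxy-3,5-dimethoxybenzaldehyde)
Product: 2 4-(benzyloxy)-3,5-dimethoxybenzaldehyde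
Conditions: BnBr, K2CO3, DMF, 60 °C
Reagents that add atoms: benzyl bromide, BrCc1ccccc1
Why: Williamson etherification of the acidic 2,6-dimethoxyphenol under carbonate conditions, which leave the aldehyde untouched.

**Step 2**
Reactants: 2 4-(benzyloxy)-3,5-dimethoxybenzaldehyde; 3 (2-carboxyethyl)triphenylphosphonium bromide
Product: 5 (E)-4-[4-(benzyloxy)-3,5-dimethoxyphenyl]but-3-enoic acid, via carboxylate ylide 4 (not isolated)
Conditions: NaHMDS (2 equiv per 3), THF, 0 °C; then 2, −78 °C → rt; aq. HCl work-up; recrystallisation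
Reagents that add atoms: none
Why: Wittig olefination through the doubly deprotonated ylide 4; carboxylate-bearing ylides should favour the (E)-alkene with aromatic aldehydes, and crystallisation of the acid should remove any (Z)-isomer.

**Step 3**
Reactants: 5 (E)-4-[4-(benzyloxy)-3,5-dimethoxyphenyl]but-3-enoic acid; 6 (S)-4-benzyloxazolidin-2-one
Product: 8 (S)-4-benzyl-3-{(E)-4-[4-(benzyloxy)-3,5-dimethoxyphenyl]but-3-enoyl}oxazolidin-2-one, via mixed pivalic anhydride 7 (not isolated)
Conditions: PivCl, Et3N, THF, −20 °C; then LiCl, 6, −20 °C → rt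
Reagents that add atoms: none
Why: N-acylation of the oxazolidinone through the mixed anhydride under LiCl/Et3N activation, mild enough to keep the β,γ-double bond in conjugation with the arene.

**Step 4**
Reactants: 8 (S)-4-benzyl-3-{(E)-4-[4-(benzyloxy)-3,5-dimethoxyphenyl]but-3-enoyl}oxazolidin-2-one; 2 4-(benzyloxy)-3,5-dimethoxybenzaldehyde
Product: 11 (2S,3S)-syn-aldol adduct (α-styryl β-hydroxy imide), via dibutylboron (Z)-dienolate 9 (not isolated), via dibutylboron aldolate 10 (not isolated)
Conditions: Bu2BOTf, i-Pr2NEt, CH2Cl2, −78 → 0 °C; then 2, −78 → 0 °C; pH 7 buffer, MeOH, 30% H2O2, 0 °C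
Reagents that add atoms: none
Why: Evans boron-mediated syn aldol: the (Z)-dienolate 9 should add at its α-carbon through a closed Zimmerman–Traxler chair on the face opposite the auxiliary benzyl group, setting the (2S) centre and the (S)-carbinol together, and oxidative work-up releases 11 from 10.

**Step 5**
Reactants: 11 (2S,3S)-syn-aldol adduct
Product: 12 tert-butyldimethylsilyl ether of 11
Conditions: TBSOTf, 2,6-lutidine, CH2Cl2, −78 → 0 °C
Reagents that add atoms: tert-butyldimethylsilyl trifluoromethanesulfonate, CC(C)(C)[Si](C)(C)OS(=O)(=O)C(F)(F)F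
Why: Silylation of the secondary hydroxyl with a silyl triflate and a hindered pyridine base at low temperature, conditions that should cause neither retro-aldol nor epimerisation of the α-centre.

**Step 6**
Reactants: 12 tert-butyldimethylsilyl ether of 11
Product: 13 (2R,3E)-4-[4-(benzyloxy)-3,5-dimethoxyphenyl]-2-{(S)-[4-(benzyloxy)-3,5-dimethoxyphenyl](tert-butyldimethylsilyloxy)methyl}but-3-en-1-ol
Conditions: LiBH4, MeOH (1 equiv), THF, 0 °C
Reagents that add atoms: none
Why: Borohydride reduction of the exocyclic imide carbonyl should release the primary alcohol and the auxiliary without touching the silyl ether, the styrene or either stereocentre.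

**Step 7**
Reactants: 13 silyl-protected homoallylic alcohol; 14 chloromethyl phenyl selenide
Product: 16 (phenylselanyl)methyl ether of 13, via sodium alkoxide 15 (not isolated)
Conditions: NaH, 14, Bu4NI (cat.), THF–DMF, 0 °C → rt
Reagents that add atoms: none
Why: Williamson O-alkylation of the alkoxide with the activated α-chloro selenide under iodide catalysis; having the electrophile present from the start at 0 °C should trap the alkoxide before the silyl group can migrate between the 1,3-oxygens.

**Step 8**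
Reactants: 16 (phenylselanyl)methyl ether of 13
Product: 19 tert-butyl{(S)-[4-(benzyloxy)-3,5-dimethoxyphenyl][(3R,4R)-4-[4-(benzyloxy)-3,5-dimethoxybenzyl]oxolan-3-yl]methoxy}dimethylsilane, via alkoxymethyl radical 17 (not isolated), via benzylic radical 18 (not isolated)
Conditions: Bu3SnH, AIBN (cat.), PhH (0.01 M), 80 °C, syringe-pump addition of the stannane
Reagents that add atoms: none
Why: The tributyltin radical abstracts the phenylselanyl group of 16 to give the nucleophilic alkoxymethyl radical 17, which adds to the proximal styrene carbon to leave benzylic radical 18; hydrogen transfer from the stannane then gives the arylmethyl group and carries the chain. The closest known reaction type is the tin hydride-mediated cyclisation of (phenylselanyl)methyl ethers of homoallylic alcohols to 3- and 3,4-substituted oxolanes. The oxolane closes in the 5-exo-trig mode by forming C4–C5. The new C4 centre is controlled by the existing C3 centre: in the chair-like Beckwith–Houk transition state the bulky silyloxy(aryl)methyl group sits pseudo-equatorial, which should place the new bond trans to it and give the (3R,4R) ring. The step needs ring closure to outrun direct reduction of 17 and 1,5-hydrogen transfer from the benzylic C–H, and exo to beat endo closure; the styrene acceptor, which yields a stabilised benzylic radical, together with high dilution and slow stannane addition should secure both. Any 3,4-cis isomer should be separable by chromatography at 19 or 20.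

**Step 9**
Reactants: 19 cyclised silyl ether
Product: 20 (S)-[4-(benzyloxy)-3,5-dimethoxyphenyl]{(3R,4R)-4-[4-(benzyloxy)-3,5-dimethoxybenzyl]oxolan-3-yl}methanol
Conditions: TBAF, THF, 0 °C → rt
Reagents that add atoms: none
Why: Fluoride-mediated desilylation of the secondary silyl ether; the benzyl ethers and the oxolane are inert and no stereocentre is touched.

**Step 10**
Reactants: 20 O,O'-dibenzyl alcohol
Product: 21 (S)-(4-hydroxy-3,5-dimethoxyphenyl)[(3R,4R)-4-(4-hydroxy-3,5-dimethoxybenzyl)oxolan-3-yl]methanol (target)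
Conditions: H2 (1 atm), 10% Pd/C, EtOAc, rt
Reagents that add atoms: none
Why: Catalytic hydrogenolysis of the two aryl benzyl ethers in a neutral aprotic solvent at ambient pressure, under which the secondary benzylic alcohol should survive if the reaction is stopped once the benzyl ethers are consumed.

**Compound list**
1 | syringaldehyde | COc1cc(C=O)cc(OC)c1O | starting material
2 | 4-(benzyloxy)-3,5-dimethoxybenzaldehyde | COc1cc(C=O)cc(OC)c1OCc1ccccc1 | intermediate
3 | (2-carboxyethyl)triphenylphosphonium bromide | OC(=O)CC[P+](c1ccccc1)(c1ccccc1)c1ccccc1.[Br-] | starting material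
4 | carboxylate ylide, sodium 3-(triphenyl-λ5-phosphanylidene)propanoate (not isolated) | [Na+].[O-]C(=O)CC=P(c1ccccc1)(c1ccccc1)c1ccccc1 | intermediate
5 | (E)-4-[4-(benzyloxy)-3,5-dimethoxyphenyl]but-3-enoic acid | OC(=O)C/C=C/c1cc(OC)c(OCc2ccccc2)c(OC)c1 | intermediate
6 | (S)-4-benzyloxazolidin-2-one | O=C1N[C@@H](Cc2ccccc2)CO1 | starting material
7 | mixed pivalic anhydride of 5 (not isolated) | CC(C)(C)C(=O)OC(=O)C/C=C/c1cc(OC)c(OCc2ccccc2)c(OC)c1 | intermediate
8 | (S)-4-benzyl-3-{(E)-4-[4-(benzyloxy)-3,5-dimethoxyphenyl]but-3-enoyl}oxazolidin-2-one | O=C(C/C=C/c1cc(OC)c(OCc2ccccc2)c(OC)c1)N1[C@@H](Cc2ccccc2)COC1=O | intermediate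
9 | dibutylboron (1Z,3E)-dienolate of 8 (not isolated) | CCCCB(CCCC)O/C(=C\C=C\c1cc(OC)c(OCc2ccccc2)c(OC)c1)N1[C@@H](Cc2ccccc2)COC1=O | intermediate
10 | dibutylboron aldolate of 11 (not isolated) | O=C([C@@H](/C=C/c1cc(OC)c(OCc2ccccc2)c(OC)c1)[C@H](OB(CCCC)CCCC)c1cc(OC)c(OCc2ccccc2)c(OC)c1)N1[C@@H](Cc2ccccc2)COC1=O | intermediate
11 | (4S)-4-benzyl-3-{(2S,3E)-4-[4-(benzyloxy)-3,5-dimethoxyphenyl]-2-[(S)-[4-(benzyloxy)-3,5-dimethoxyphenyl](hydroxy)methyl]but-3-enoyl}oxazolidin-2-one | O=C([C@@H](/C=C/c1cc(OC)c(OCc2ccccc2)c(OC)c1)[C@H](O)c1cc(OC)c(OCc2ccccc2)c(OC)c1)N1[C@@H](Cc2ccccc2)COC1=O | intermediate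
12 | tert-butyldimethylsilyl ether of 11 | O=C([C@@H](/C=C/c1cc(OC)c(OCc2ccccc2)c(OC)c1)[C@H](O[Si](C)(C)C(C)(C)C)c1cc(OC)c(OCc2ccccc2)c(OC)c1)N1[C@@H](Cc2ccccc2)COC1=O | intermediate
13 | (2R,3E)-4-[4-(benzyloxy)-3,5-dimethoxyphenyl]-2-{(S)-[4-(benzyloxy)-3,5-dimethoxyphenyl](tert-butyldimethylsilyloxy)methyl}but-3-en-1-ol | OC[C@@H](/C=C/c1cc(OC)c(OCc2ccccc2)c(OC)c1)[C@H](O[Si](C)(C)C(C)(C)C)c1cc(OC)c(OCc2ccccc2)c(OC)c1 | intermediate
14 | chloromethyl phenyl selenide | ClC[Se]c1ccccc1 | starting material
15 | sodium alkoxide of 13 (not isolated) | [Na+].[O-]C[C@@H](/C=C/c1cc(OC)c(OCc2ccccc2)c(OC)c1)[C@H](O[Si](C)(C)C(C)(C)C)c1cc(OC)c(OCc2ccccc2)c(OC)c1 | intermediate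
16 | (phenylselanyl)methyl ether of 13, (1S,2R,3E)-configured key-step precursor | c1ccccc1[Se]COC[C@@H](/C=C/c1cc(OC)c(OCc2ccccc2)c(OC)c1)[C@H](O[Si](C)(C)C(C)(C)C)c1cc(OC)c(OCc2ccccc2)c(OC)c1 | intermediate
17 | alkoxymethyl radical from 16 (not isolated) | [CH2]OC[C@@H](/C=C/c1cc(OC)c(OCc2ccccc2)c(OC)c1)[C@H](O[Si](C)(C)C(C)(C)C)c1cc(OC)c(OCc2ccccc2)c(OC)c1 | intermediate
18 | cyclised benzylic radical (not isolated) | COc1cc([CH][C@H]2COC[C@@H]2[C@H](O[Si](C)(C)C(C)(C)C)c2cc(OC)c(OCc3ccccc3)c(OC)c2)cc(OC)c1OCc1ccccc1 | intermediate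
19 | tert-butyl{(S)-[4-(benzyloxy)-3,5-dimethoxyphenyl][(3R,4R)-4-[4-(benzyloxy)-3,5-dimethoxybenzyl]oxolan-3-yl]methoxy}dimethylsilane | COc1cc(C[C@H]2COC[C@@H]2[C@H](O[Si](C)(C)C(C)(C)C)c2cc(OC)c(OCc3ccccc3)c(OC)c2)cc(OC)c1OCc1ccccc1 | intermediate
20 | (S)-[4-(benzyloxy)-3,5-dimethoxyphenyl]{(3R,4R)-4-[4-(benzyloxy)-3,5-dimethoxybenzyl]oxolan-3-yl}methanol | COc1cc(C[C@H]2COC[C@@H]2[C@H](O)c2cc(OC)c(OCc3ccccc3)c(OC)c2)cc(OC)c1OCc1ccccc1 | intermediate
21 | (S)-(4-hydroxy-3,5-dimethoxyphenyl)[(3R,4R)-4-(4-hydroxy-3,5-dimethoxybenzyl)oxolan-3-yl]methanol | COc1cc(C[C@H]2COC[C@@H]2[C@H](O)c2cc(OC)c(O)c(OC)c2)cc(OC)c1O | target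

**Step count and risks**
Total step count: 10. Longest linear sequence: 10 steps (1 → 21).

Steps most likely to fail:

1. Step 8 (radical closure). The alkoxymethyl radical may take hydrogen from the stannane before it closes, or chair and boat transition states may compete and erode the trans selectivity at C4. The fallback closes the same C4–C5 bond by a polar route and sets out from 13. O-Alkylation with (iodomethyl)tributylstannane (NaH, THF–DMF, 0 °C) would give the (tributylstannyl)methyl ether F1. Tin–lithium exchange with n-BuLi in THF at −78 °C would give the α-alkoxymethyllithium F2. Its intramolecular 5-exo carbolithiation of the styrene runs with no hydrogen donor present, and quenching the resulting benzylic lithium with methanol would come back to the route at 19.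

2. Step 7 (selenomethyl ether formation). Under alkoxide conditions the silyl group may migrate from the secondary to the primary oxygen, or O-alkylation by the α-chloro selenide may be slow. The fallback assembles the O–CH2–Se unit without an alkoxide and sets out from 13. Dimethyl sulfide and benzoyl peroxide in MeCN at 0 °C (Pummerer-type methylthiomethylation) would give the methylthiomethyl ether F3. Sulfuryl chloride in CH2Cl2 at −78 °C, with cyclohexene to scavenge the sulfenyl chloride, would convert it into the chloromethyl ether F4, used crude. Displacement with sodium benzeneselenolate (from diphenyl diselenide and NaBH4, EtOH–THF, 0 °C) would come back to the route at 16.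

3. Step 4 (aldol). The aryl-conjugated dienolate is stabilised and the trialkoxybenzaldehyde is a weak electrophile, so the addition may stall, revert by retro-aldol, or lose α-regiocontrol and facial control. The fallback attaches the aryl group to the alkene after the aldol and sets out from 6. N-Acylation with crotonyl chloride (n-BuLi, THF, −78 °C) would give (S)-4-benzyl-3-[(E)-but-2-enoyl]oxazolidin-2-one F5. Its dibutylboron dienolate (Bu2BOTf, Et3N) should undergo the α-selective syn aldol with 2 to give the α-vinyl adduct F6, and silylation (TBSOTf, 2,6-lutidine) would give its silyl ether F7. Cross-metathesis of F7 with 4-(benzyloxy)-3,5-dimethoxystyrene F8 (from 2 by Wittig methylenation with Ph3P=CH2), using a second-generation Grubbs catalyst in CH2Cl2 at 40 °C, should deliver the (E)-styrene and come back to the route at 12.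

**Further compounds**
F1 | step 8 | (tributylstannyl)methyl ether of 13 | CCCC[Sn](CCCC)(CCCC)COC[C@@H](/C=C/c1cc(OC)c(OCc2ccccc2)c(OC)c1)[C@H](O[Si](C)(C)C(C)(C)C)c1cc(OC)c(OCc2ccccc2)c(OC)c1
F2 | step 8 | α-alkoxymethyllithium from F1 | [Li]COC[C@@H](/C=C/c1cc(OC)c(OCc2ccccc2)c(OC)c1)[C@H](O[Si](C)(C)C(C)(C)C)c1cc(OC)c(OCc2ccccc2)c(OC)c1
F3 | step 7 | methylthiomethyl ether of 13 | CSCOC[C@@H](/C=C/c1cc(OC)c(OCc2ccccc2)c(OC)c1)[C@H](O[Si](C)(C)C(C)(C)C)c1cc(OC)c(OCc2ccccc2)c(OC)c1
F4 | step 7 | chloromethyl ether of 13 | ClCOC[C@@H](/C=C/c1cc(OC)c(OCc2ccccc2)c(OC)c1)[C@H](O[Si](C)(C)C(C)(C)C)c1cc(OC)c(OCc2ccccc2)c(OC)c1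
F5 | step 4 | (S)-4-benzyl-3-[(E)-but-2-enoyl]oxazolidin-2-one | C/C=C/C(=O)N1[C@@H](Cc2ccccc2)COC1=O
F6 | step 4 | (4S)-4-benzyl-3-{(2S)-2-[(S)-[4-(benzyloxy)-3,5-dimethoxyphenyl](hydroxy)methyl]but-3-enoyl}oxazolidin-2-one | O=C([C@@H](C=C)[C@H](O)c1cc(OC)c(OCc2ccccc2)c(OC)c1)N1[C@@H](Cc2ccccc2)COC1=O
F7 | step 4 | tert-butyldimethylsilyl ether of F6 | O=C([C@@H](C=C)[C@H](O[Si](C)(C)C(C)(C)C)c1cc(OC)c(OCc2ccccc2)c(OC)c1)N1[C@@H](Cc2ccccc2)COC1=O
F8 | step 4 | 4-(benzyloxy)-3,5-dimethoxystyrene | C=Cc1cc(OC)c(OCc2ccccc2)c(OC)c1
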